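**Retrosynthetic overview**
1. Ring C (ten-membered carbocycle, nine-membered through the furanone oxygen) is closed last at C4=C5 by ring-closing metathesis of a seco-diene.
2. The C8 ester is installed with inversion (Mitsunobu) on an (8S)-alcohol.
3. C7–C8 joins fragment 1 (furanone aldehyde) and fragment 2 (bromobutenolide) by a zinc Barbier allylation; ring B comes from a Pd-catalysed carbonylative lactonization.
4. C3–C4 is formed by a Pd-catalysed C–H alkenylation of a 5-unsubstituted 3(2H)-furanone (ring A) with 2-bromopropene; C10 comes from (R)-lactic acid by Seebach alkylation.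
5. Ring order: A (furanone), then B (butenolide, later the α-methylene lactone), then C (macrocycle).

Numbering: C1–C15 are germacrane locants of 27 (C1 ketone, C3 furanone carbon on oxygen, C4=C5, C6 lactone O–CH, C7, C8 ester carbon, C9, C10 quaternary, C11=C13, C12 lactone carbonyl, C14 and C15 methyls). Compound names use their own ring numbering.
Assumption: (S,S)-ProPhenol is taken to give the (R)-carbinol in step 9; if the sense of induction is the reverse, the (R,R)-ligand is used.

**Fragment 1 (steps 1–7)**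

Step 1
Reactants: 1 (R)-lactic acid; 2 pivalaldehyde
Product: 3 (2R,5R)-2-tert-butyl-5-methyl-1,3-dioxolan-4-one
Conditions: p-TsOH·H2O (cat.), H2SO4 (cat.), pentane, reflux, Dean–Stark; recrystallize at −78 °C
Reagents that add atoms: none
Why: Seebach acetalization under thermodynamic control gives the cis-dioxolanone, so the new acetal center is (R) with tert-butyl cis to methyl while C5 keeps its (R) configuration.

Step 2
Reactants: 3 (2R,5R)-2-tert-butyl-5-methyl-1,3-dioxolan-4-one; 4 allyl bromide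
Product: 5 (2R,5S)-2-tert-butyl-5-methyl-5-(prop-2-en-1-yl)-1,3-dioxolan-4-one
Conditions: LiN(i-Pr)2, THF, −78 °C; then 4, −78 → −20 °C
Reagents that add atoms: none
Why: Seebach self-regeneration of stereocenters: the lithium enolate is alkylated on the face opposite the tert-butyl group, so allyl takes the place of the former hydrogen and the quaternary center (future C10) is set as (S).

Step 3
Reactants: 5 (2R,5S)-2-tert-butyl-5-methyl-5-(prop-2-en-1-yl)-1,3-dioxolan-4-one
Product: 7 (2R,5S)-2-tert-butyl-5-(1,3-dioxolan-2-ylmethyl)-5-methyl-1,3-dioxolan-4-one, via dioxolanone aldehyde 6 (not isolated)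
Conditions: O3, CH2Cl2, −78 °C; PPh3, −78 → 25 °C; then HOCH2CH2OH, HC(OMe)3, p-TsOH·H2O (cat.), 25 °C
Reagents that add atoms: ethylene glycol, OCCO
Why: Ozonolysis with reductive work-up cleaves the terminal alkene to aldehyde 6 (future C8), which is protected at once by acid-catalysed acetalization so that it survives two organomagnesium steps; no stereocenter is touched.

Step 4
Reactants: 7 (2R,5S)-2-tert-butyl-5-(1,3-dioxolan-2-ylmethyl)-5-methyl-1,3-dioxolan-4-one
Product: 8 (2S)-3-(1,3-dioxolan-2-yl)-2-hydroxy-N-methoxy-N,2-dimethylpropanamide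
Conditions: MeNH(OMe)·HCl (3 equiv), i-PrMgCl (6 equiv), THF, −20 → 0 °C
Reagents that add atoms: N,O-dimethylhydroxylamine hydrochloride, CNOC.Cl
Why: Weinreb amide formation by attack of ClMgN(OMe)Me on the lactone carbonyl, the hemiacetal alkoxide collapsing on work-up with loss of pivalaldehyde to free the tertiary alcohol; the quaternary center is not involved.

Step 5
Reactants: 8 (2S)-3-(1,3-dioxolan-2-yl)-2-hydroxy-N-methoxy-N,2-dimethylpropanamide; 9 ethynylmagnesium bromide
Product: 10 (4S)-5-(1,3-dioxolan-2-yl)-4-hydroxy-4-methylpent-1-yn-3-one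
Conditions: 9 (3.5 equiv), THF, 0 → 25 °C; aq NH4Cl
Reagents that add atoms: none
Why: Weinreb ketone synthesis: one equivalent deprotonates the alcohol and the next adds only once because the magnesium chelate persists until work-up, installing C2 and C3 as a terminal ynone.

Step 6
Reactants: 10 (4S)-5-(1,3-dioxolan-2-yl)-4-hydroxy-4-methylpent-1-yn-3-one
Product: 12 (2S)-2-(1,3-dioxolan-2-ylmethyl)-2-methylfuran-3(2H)-one, via diethylamino enone 11 (not isolated)
Conditions: Et2NH, EtOH, 25 °C; then AcOH, H2O, 25 °C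
Reagents that add atoms: none
Why: Conjugate addition of Et2NH gives enaminone 11, and under mild acid the tertiary hydroxyl adds to the iminium carbon and expels Et2NH (5-exo addition–elimination), the classical 3(2H)-furanone synthesis from α'-hydroxy ynones, closing ring A while the dioxolane survives.

Step 7
Reactants: 12 (2S)-2-(1,3-dioxolan-2-ylmethyl)-2-methylfuran-3(2H)-one; 13 2-bromopropene
Product: 14 (2S)-2-(1,3-dioxolan-2-ylmethyl)-2-methyl-5-(prop-1-en-2-yl)furan-3(2H)-one
Conditions: Pd(OAc)2 (5 mol %), PCy3·HBF4 (10 mol %), t-BuCO2H (30 mol %), K2CO3 (2 equiv), 13 (3 equiv), toluene, 100 °C, sealed tube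
Reagents that add atoms: none
Why: Proposed new method: oxidative addition of 13 to zerovalent palladium gives an isopropenylpalladium bromide (divalent palladium) that exchanges bromide for pivalate and cleaves the C–H bond at ring position 5 of the furanone (germacrane C3, the most acidic sp2 C–H, alpha to the ring oxygen as in furan or chromone C2–H) by concerted metalation–deprotonation, and reductive elimination forges C3–C4; a competing Heck-type carbopalladation would also place the alkenyl group on this carbon (beta carbon of the enone), so both manifolds converge on one regioisomer, and the hydrogen-free quaternary center cannot epimerize; the closest known reaction type is the carboxylate-assisted direct C–H arylation and alkenylation of furans, azoles and chromones with organic halides, not yet shown for 3(2H)-furanones.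

**Fragment 2 (steps 8–13)**

Step 8
Reactants: 15 propargyl alcohol
Product: 16 tert-butyldimethyl(prop-2-yn-1-yloxy)silane
Conditions: t-BuMe2SiCl, imidazole, CH2Cl2, 0 → 25 °C
Reagents that add atoms: tert-butyldimethylsilyl chloride, CC(C)(C)[Si](C)(C)Cl
Why: Silyl protection of the primary alcohol, so that only the secondary hydroxyl made in step 9 directs the hydroalumination of step 10.

Step 9
Reactants: 16 tert-butyldimethyl(prop-2-yn-1-yloxy)silane; 17 (E)-crotonaldehyde
Product: 18 (4R,5E)-1-[(tert-butyldimethylsilyl)oxy]hept-5-en-2-yn-4-ol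
Conditions: Me2Zn, (S,S)-ProPhenol (20 mol %), Ph3PO (40 mol %), toluene, 0 °C; then 17
Reagents that add atoms: none
Why: Trost zinc–ProPhenol enantioselective alkynylation of an enal: the dinuclear zinc catalyst delivers the alkynyl group to one aldehyde face and sets C6 as (R).

Step 10
Reactants: 18 (4R,5E)-1-[(tert-butyldimethylsilyl)oxy]hept-5-en-2-yn-4-ol
Product: 19 (2Z,4R,5E)-1-[(tert-butyldimethylsilyl)oxy]-2-iodohepta-2,5-dien-4-ol
Conditions: NaAlH2(OCH2CH2OMe)2, THF, 0 → 25 °C; then I2, −78 °C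
Reagents that add atoms: iodine, II
Why: Hydroxyl-directed trans-hydroalumination of the propargylic alcohol puts hydride on the proximal and aluminium on the distal alkyne carbon through a five-membered alkoxyaluminate, and iodinolysis with retention gives the (Z)-vinyl iodide with iodine cis to the carbinol.

Step 11
Reactants: 19 (2Z,4R,5E)-1-[(tert-butyldimethylsilyl)oxy]-2-iodohepta-2,5-dien-4-ol
Product: 20 (5R)-3-{[(tert-butyldimethylsilyl)oxy]methyl}-5-[(1E)-prop-1-en-1-yl]furan-2(5H)-one
Conditions: CO (1 atm), PdCl2(PPh3)2 (5 mol %), K2CO3, THF, 25 °C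
Reagents that add atoms: carbon monoxide, [C-]#[O+]
Why: Pd-catalysed carbonylative lactonization of a (Z)-γ-iodo allylic alcohol: oxidative addition, CO insertion and capture of the acylpalladium by the cis hydroxyl close ring B and install C12 at 25 °C without touching C6.

Step 12
Reactants: 20 (5R)-3-{[(tert-butyldimethylsilyl)oxy]methyl}-5-[(1E)-prop-1-en-1-yl]furan-2(5H)-one
Product: 21 (5R)-3-(hydroxymethyl)-5-[(1E)-prop-1-en-1-yl]furan-2(5H)-one
Conditions: HF·pyridine, pyridine, THF, 0 → 25 °C
Reagents that add atoms: none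
Why: Acidic fluoride desilylation avoids the basic conditions that could epimerize the γ-position of the butenolide.

Step 13
Reactants: 21 (5R)-3-(hydroxymethyl)-5-[(1E)-prop-1-en-1-yl]furan-2(5H)-one
Product: 22 (5R)-3-(bromomethyl)-5-[(1E)-prop-1-en-1-yl]furan-2(5H)-one
Conditions: CBr4, PPh3, CH2Cl2, 0 °C
Reagents that add atoms: carbon tetrabromide, BrC(Br)(Br)Br
Why: Appel bromination of the primary allylic alcohol under neutral conditions gives the Barbier partner.

**Union and endgame (steps 14–16)**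

Step 14
Reactants: 14 (2S)-2-(1,3-dioxolan-2-ylmethyl)-2-methyl-5-(prop-1-en-2-yl)furan-3(2H)-one; 22 (5R)-3-(bromomethyl)-5-[(1E)-prop-1-en-1-yl]furan-2(5H)-one
Product: 24 (4R,5R)-4-{(1S)-1-hydroxy-2-[(2S)-2-methyl-3-oxo-5-(prop-1-en-2-yl)-2,3-dihydrofuran-2-yl]ethyl}-3-methylidene-5-[(1E)-prop-1-en-1-yl]oxolan-2-one, via furanone aldehyde 23 (not isolated)
Conditions: p-TsOH·H2O (10 mol %), THF/H2O (4:1), 45 °C; then sat. aq NH4Cl, 22 (1.5 equiv), Zn dust, 0 → 25 °C
Reagents that add atoms: water, O
Why: Acetal hydrolysis frees aldehyde 23, and the zinc Barbier allylation (allylzinc from 22 reacting at its γ-carbon, SE2') passes through a Zimmerman–Traxler chair in which the ring-locked (E)-type allylzinc is attacked anti to the propenyl group, setting C7 as (R) (trans lactone) and, with the aldehyde substituent equatorial, the anti carbinol C8 as (S).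

Step 15
Reactants: 24 (4R,5R)-4-{(1S)-1-hydroxy-2-[(2S)-2-methyl-3-oxo-5-(prop-1-en-2-yl)-2,3-dihydrofuran-2-yl]ethyl}-3-methylidene-5-[(1E)-prop-1-en-1-yl]oxolan-2-one; 25 (R)-2-methylbutanoic acid
Product: 26 (1R)-2-[(2S)-2-methyl-3-oxo-5-(prop-1-en-2-yl)-2,3-dihydrofuran-2-yl]-1-{(2R,3R)-4-methylidene-5-oxo-2-[(1E)-prop-1-en-1-yl]oxolan-3-yl}ethyl (2R)-2-methylbutanoate
Conditions: PPh3, i-PrO2CN=NCO2i-Pr, 25 (2 equiv), toluene, 0 → 25 °C
Reagents that add atoms: none
Why: Mitsunobu esterification: the alkoxyphosphonium of the (8S)-alcohol is displaced by the carboxylate with inversion, which installs the (R)-2-methylbutanoate and corrects C8 to (R) in one operation without touching the stereocenter of the acid.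

Step 16
Reactants: 26 (1R)-2-[(2S)-2-methyl-3-oxo-5-(prop-1-en-2-yl)-2,3-dihydrofuran-2-yl]-1-{(2R,3R)-4-methylidene-5-oxo-2-[(1E)-prop-1-en-1-yl]oxolan-3-yl}ethyl (2R)-2-methylbutanoate
Product: 27 (4Z,6R,7R,8R,10S)-8-[(2R)-2-methylbutanoyloxy]-1-oxo-3,10-epoxygermacra-2,4,11(13)-trien-12,6-olide (target)
Conditions: second-generation Hoveyda–Grubbs catalyst, RuCl2(H2IMes)(=CH-C6H4-2-O-i-Pr) (15 mol %, two portions), 1,4-benzoquinone (30 mol %), toluene (1 mM), 100 °C, argon sparge
Reagents that add atoms: none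
Why: Ring-closing metathesis: the ruthenium carbene formed at the propenyl group engages the isopropenyl group to close ring C with loss of propene, and the nine-membered oxacycle can only hold the (Z)-trisubstituted C4=C5 olefin.

**Compound list**
1 | (R)-lactic acid, (2R)-2-hydroxypropanoic acid | C[C@@H](O)C(=O)O | starting material
2 | pivalaldehyde, 2,2-dimethylpropanal | CC(C)(C)C=O | starting material
3 | (2R,5R)-2-tert-butyl-5-methyl-1,3-dioxolan-4-one | C[C@H]1O[C@@H](C(C)(C)C)OC1=O | intermediate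
4 | allyl bromide, 3-bromoprop-1-ene | C=CCBr | starting material
5 | (2R,5S)-2-tert-butyl-5-methyl-5-(prop-2-en-1-yl)-1,3-dioxolan-4-one | C=CC[C@]1(C)O[C@@H](C(C)(C)C)OC1=O | intermediate
6 | (2R,5S)-2-tert-butyl-5-methyl-5-(2-oxoethyl)-1,3-dioxolan-4-one | O=CC[C@]1(C)O[C@@H](C(C)(C)C)OC1=O | intermediate
7 | (2R,5S)-2-tert-butyl-5-(1,3-dioxolan-2-ylmethyl)-5-methyl-1,3-dioxolan-4-one | C1COC(C[C@]2(C)O[C@@H](C(C)(C)C)OC2=O)O1 | intermediate
8 | (2S)-3-(1,3-dioxolan-2-yl)-2-hydroxy-N-methoxy-N,2-dimethylpropanamide | C1COC(C[C@](C)(O)C(=O)N(C)OC)O1 | intermediate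
9 | ethynylmagnesium bromide | C#C[Mg]Br | starting material
10 | (4S)-5-(1,3-dioxolan-2-yl)-4-hydroxy-4-methylpent-1-yn-3-one | C1COC(C[C@](C)(O)C(=O)C#C)O1 | intermediate
11 | (1E,4S)-1-(diethylamino)-5-(1,3-dioxolan-2-yl)-4-hydroxy-4-methylpent-1-en-3-one | C1COC(C[C@](C)(O)C(=O)/C=C/N(CC)CC)O1 | intermediate
12 | (2S)-2-(1,3-dioxolan-2-ylmethyl)-2-methylfuran-3(2H)-one | C1COC(C[C@]2(C)OC=CC2=O)O1 | intermediate
13 | 2-bromopropene | CC(Br)=C | starting material
14 | (2S)-2-(1,3-dioxolan-2-ylmethyl)-2-methyl-5-(prop-1-en-2-yl)furan-3(2H)-one | C1COC(C[C@]2(C)OC(C(C)=C)=CC2=O)O1 | intermediate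
15 | propargyl alcohol, prop-2-yn-1-ol | C#CCO | starting material
16 | tert-butyldimethyl(prop-2-yn-1-yloxy)silane | C#CCO[Si](C)(C)C(C)(C)C | intermediate
17 | (E)-crotonaldehyde, (2E)-but-2-enal | C/C=C/C=O | starting material
18 | (4R,5E)-1-[(tert-butyldimethylsilyl)oxy]hept-5-en-2-yn-4-ol | CC(C)(C)[Si](C)(C)OCC#C[C@H](O)/C=C/C | intermediate
19 | (2Z,4R,5E)-1-[(tert-butyldimethylsilyl)oxy]-2-iodohepta-2,5-dien-4-ol | CC(C)(C)[Si](C)(C)OC/C(I)=C/[C@H](O)/C=C/C | intermediate
20 | (5R)-3-{[(tert-butyldimethylsilyl)oxy]methyl}-5-[(1E)-prop-1-en-1-yl]furan-2(5H)-one | CC(C)(C)[Si](C)(C)OCC1=C[C@@H](/C=C/C)OC1=O | intermediate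
21 | (5R)-3-(hydroxymethyl)-5-[(1E)-prop-1-en-1-yl]furan-2(5H)-one | OCC1=C[C@@H](/C=C/C)OC1=O | intermediate
22 | (5R)-3-(bromomethyl)-5-[(1E)-prop-1-en-1-yl]furan-2(5H)-one | BrCC1=C[C@@H](/C=C/C)OC1=O | intermediate
23 | [(2S)-2-methyl-3-oxo-5-(prop-1-en-2-yl)-2,3-dihydrofuran-2-yl]acetaldehyde | O=CC[C@]1(C)OC(C(C)=C)=CC1=O | intermediate
24 | (4R,5R)-4-{(1S)-1-hydroxy-2-[(2S)-2-methyl-3-oxo-5-(prop-1-en-2-yl)-2,3-dihydrofuran-2-yl]ethyl}-3-methylidene-5-[(1E)-prop-1-en-1-yl]oxolan-2-one | C=C1C(=O)O[C@H](/C=C/C)[C@H]1[C@@H](O)C[C@]1(C)OC(C(C)=C)=CC1=O | intermediate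
25 | (R)-2-methylbutanoic acid | CC[C@@H](C)C(=O)O | starting material
26 | (1R)-2-[(2S)-2-methyl-3-oxo-5-(prop-1-en-2-yl)-2,3-dihydrofuran-2-yl]-1-{(2R,3R)-4-methylidene-5-oxo-2-[(1E)-prop-1-en-1-yl]oxolan-3-yl}ethyl (2R)-2-methylbutanoate | C=C1C(=O)O[C@H](/C=C/C)[C@H]1[C@H](OC(=O)[C@H](C)CC)C[C@]1(C)OC(C(C)=C)=CC1=O | intermediate
27 | (4Z,6R,7R,8R,10S)-8-[(2R)-2-methylbutanoyloxy]-1-oxo-3,10-epoxygermacra-2,4,11(13)-trien-12,6-olide | C=C1C(=O)O[C@@H]2/C=C(/C)C3=CC(=O)[C@](C)(C[C@@H](OC(=O)[C@H](C)CC)[C@@H]12)O3 | target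

**Step count**
Total steps: 16 (fragment 1: steps 1–7; fragment 2: steps 8–13; endgame: steps 14–16).
Longest linear sequence: 10 steps (steps 1–7, then 14–16).

**Three steps most likely to fail**

Step 7 (new C–H alkenylation). Risks are alkenylation at the carbon alpha to the ketone, ring opening, or further Heck reaction of the product diene. The fallback uses known chemistry and sets out from Weinreb amide 8. The lithium acetylide of 2-methylbut-1-en-3-yne (n-BuLi, THF, −78 °C) is added to 8 to give (6S)-7-(1,3-dioxolan-2-yl)-6-hydroxy-2,6-dimethylhept-1-en-3-yn-5-one F1. Cycloisomerization of this γ-hydroxy ynone (Ph3PAuCl/AgOTf cat., toluene, 25 °C, or Et2NH then AcOH) closes the furanone with the isopropenyl group already in place. The route comes back at 14.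

Step 15 (Mitsunobu on a hindered secondary alcohol). Risks are elimination towards a diene or no reaction. The fallback avoids the inversion by making the C8 epimer directly, and sets out from bromide 22 and acetal 14. Compound 22 is converted with Zn dust and Bu3SnCl (THF/sat. aq NH4Cl) into (5R)-5-[(1E)-prop-1-en-1-yl]-3-[(tributylstannyl)methyl]furan-2(5H)-one F2. Aldehyde 23, this time isolated after hydrolysis of 14, is treated with F2 and BF3·OEt2 (CH2Cl2, −78 °C, KF work-up). The open antiperiplanar transition state of Lewis-acid-promoted allylstannane additions is syn-selective and attack is again anti to the propenyl group, giving (4R,5R)-4-{(1R)-1-hydroxy-2-[(2S)-2-methyl-3-oxo-5-(prop-1-en-2-yl)-2,3-dihydrofuran-2-yl]ethyl}-3-methylidene-5-[(1E)-prop-1-en-1-yl]oxolan-2-one F3. Esterification of F3 with 25 with retention (N,N'-dicyclohexylcarbodiimide, DMAP cat., CH2Cl2) comes back to the route at 26.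

Step 16 (ring-closing metathesis to a strained trisubstituted olefin next to an α-methylene lactone). Risks are catalyst loss on the electron-poor exocyclic olefin, isomerization of that olefin, or oligomers. The fallback masks the methylene lactone and sets out from 26. Conjugate addition of Me2NH (THF, 0 °C) gives the C11-epimeric 13-(dimethylamino)-11,13-dihydro derivative of 26 F4. Metathesis of its p-TsOH salt (second-generation Hoveyda–Grubbs catalyst, toluene, 100 °C) on the now saturated lactone gives the 13-(dimethylamino)-11,13-dihydro derivative of 27 F5. MeI converts F5 into the trimethylammonium iodide of F5 F6, and aq NaHCO3 eliminates trimethylamine to restore the C11=C13 olefin. The route comes back at 27.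

**Further compounds**
F1 | step 7 | (6S)-7-(1,3-dioxolan-2-yl)-6-hydroxy-2,6-dimethylhept-1-en-3-yn-5-one | C1COC(C[C@](C)(O)C(=O)C#CC(C)=C)O1
F2 | step 15 | (5R)-5-[(1E)-prop-1-en-1-yl]-3-[(tributylstannyl)methyl]furan-2(5H)-one | CCCC[Sn](CCCC)(CCCC)CC1=C[C@@H](/C=C/C)OC1=O
F3 | step 15 | (4R,5R)-4-{(1R)-1-hydroxy-2-[(2S)-2-methyl-3-oxo-5-(prop-1-en-2-yl)-2,3-dihydrofuran-2-yl]ethyl}-3-methylidene-5-[(1E)-prop-1-en-1-yl]oxolan-2-one | C=C1C(=O)O[C@H](/C=C/C)[C@H]1[C@H](O)C[C@]1(C)OC(C(C)=C)=CC1=O
F4 | step 16 | 13-(dimethylamino)-11,13-dihydro derivative of 26 (C11 epimers) | CN(C)CC1C(=O)O[C@H](/C=C/C)[C@H]1[C@H](OC(=O)[C@H](C)CC)C[C@]1(C)OC(C(C)=C)=CC1=O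
F5 | step 16 | 13-(dimethylamino)-11,13-dihydro derivative of 27 (C11 epimers) | CN(C)CC1C(=O)O[C@@H]2/C=C(/C)C3=CC(=O)[C@](C)(C[C@@H](OC(=O)[C@H](C)CC)[C@@H]12)O3
F6 | step 16 | trimethylammonium iodide of F5 | C[N+](C)(C)CC1C(=O)O[C@@H]2/C=C(/C)C3=CC(=O)[C@](C)(C[C@@H](OC(=O)[C@H](C)CC)[C@@H]12)O3.[I-]
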